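**Retrosynthetic overview**
1. Ring A (the lactol) is closed last: the C1 hemiacetal forms when a vinyl group on a 2‑aryl‑THF is cleaved to the aldehyde next to the free C3 benzylic OH; only desilylation follows.
2. Ring B (the THF) is closed before that: the O5–C4 bond is made by displacing a primary tosylate in a triol obtained by reducing a γ‑lactone.
3. Key coupling: the C3a–C3 bond is made by an anti‑aldol between the enolate of a cis‑5‑aryl‑4‑vinyl‑γ‑butyrolactone (one aryl plus the C4 core) and a silylated vanillin (the other aryl); this sets C3a and C3.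
4. The lactone comes from a catalytic asymmetric anti‑allylboration of a second silylated vanillin with an (E)‑γ‑substituted allyl‑Bpin built from but‑3‑yn‑1‑ol (sets C6 and C6a), then oxidative lactonisation.
5. The two aryl aldehydes are made in parallel from catechol and p‑cresol. Ring order: temporary lactone → THF ring B → lactol ring A.

Assumption: the SMILES is followed literally, i.e. (1R,3S,3aS,6R,6aS) with H‑3a and H‑6a trans (a trans‑fused bicycle) and each aryl cis to the substituent on its neighbouring ring‑fusion carbon.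

Labels used below (furo[3,4‑c]furan locants of the target): C1 = CH(OH), C3 = ArCH in the lactol ring, C3a and C6a = ring‑fusion CH, C4 = OCH2, C6 = ArCH in the THF ring.

**Route**

Step 1
Reactants: 1 catechol (benzene‑1,2‑diol)
Product: 2 guaiacol (2‑methoxyphenol)
Conditions: MeI (1.0 equiv), K2CO3, acetone, reflux
Reagents that add atoms: iodomethane, CI
Why: Williamson mono‑O‑methylation; with one equivalent of MeI the mono‑ether is the main product and is separated from catechol and veratrole by base extraction and distillation.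

Step 2
Reactants: 2 guaiacol
Product: 3 4‑bromo‑2‑methoxyphenol
Conditions: NBS (1.0 equiv), MeCN, 0 °C → rt
Reagents that add atoms: N‑bromosuccinimide, O=C1CCC(=O)N1Br
Why: Electrophilic aromatic bromination goes para to the free OH (the stronger donor), giving the vanillin‑type 1,3,4‑pattern.

Step 3
Reactants: 3 4‑bromo‑2‑methoxyphenol
Product: 4 (4‑bromo‑2‑methoxyphenoxy)triisopropylsilane
Conditions: TIPSCl, imidazole, DMF, rt
Reagents that add atoms: triisopropylsilyl chloride, CC(C)[Si](Cl)(C(C)C)C(C)C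
Why: Phenol silylation; TIPS is chosen for this ring because it must survive BuLi, the acid catalyst, LDA, hydride and the later acidic removal of an alkyl TBS ether.

Step 4
Reactants: 4 aryl bromide
Product: 5 3‑methoxy‑4‑[(triisopropylsilyl)oxy]benzaldehyde
Conditions: n‑BuLi, THF, −78 °C; then DMF, −78 °C → rt
Reagents that add atoms: N,N‑dimethylformamide, CN(C)C=O
Why: Br–Li exchange followed by Bouveault formylation; the silyloxy group is para to the carbanion, so no retro‑Brook shift occurs.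

Step 5
Reactants: 6 but‑3‑yn‑1‑ol
Product: 7 (but‑3‑yn‑1‑yloxy)(tert‑butyl)dimethylsilane
Conditions: TBSCl, imidazole, CH2Cl2, rt
Reagents that add atoms: tert‑butyldimethylsilyl chloride, CC(C)(C)[Si](C)(C)Cl
Why: Silyl protection of the alcohol so it tolerates hydroboration and the carbenoid step.

Step 6
Reactants: 7 silyl butynyl ether
Product: 8 (E)‑tert‑butyldimethyl{[4‑(4,4,5,5‑tetramethyl‑1,3,2‑dioxaborolan‑2‑yl)but‑3‑en‑1‑yl]oxy}silane
Conditions: HBpin, Cp2Zr(H)Cl (5 mol%), Et3N (10 mol%), neat, 60 °C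
Reagents that add atoms: pinacolborane, [H]B1OC(C)(C)C(C)(C)O1
Why: Zirconium‑catalysed syn‑hydroboration of the terminal alkyne gives the (E)‑alkenylboronate only.

Step 7
Reactants: 8 (E)‑alkenyl‑Bpin
Product: 9 (E)‑tert‑butyldimethyl{[5‑(4,4,5,5‑tetramethyl‑1,3,2‑dioxaborolan‑2‑yl)pent‑3‑en‑1‑yl]oxy}silane
Conditions: BrCH2Cl, n‑BuLi, THF, −78 °C → rt
Reagents that add atoms: bromochloromethane, ClCBr
Why: Matteson homologation (LiCH2Cl ate complex, 1,2‑alkenyl shift) inserts CH2 with retention of the E geometry, giving a configurationally stable γ‑substituted allylboronate.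

Step 8
Reactants: 5 aldehyde; 9 (E)‑allyl‑Bpin
Product: 10 (1R,2R)‑2‑{2‑[(tert‑butyldimethylsilyl)oxy]ethyl}‑1‑{3‑methoxy‑4‑[(triisopropylsilyl)oxy]phenyl}but‑3‑en‑1‑ol (anti)
Conditions: (R)‑TRIP phosphoric acid (5 mol%), toluene, 4 Å MS, −30 °C
Reagents that add atoms: none
Why: Chiral‑phosphoric‑acid‑catalysed allylboration through a closed chair transition state; the (E)‑γ‑substituent gives the anti diad and the (R)‑catalyst directs Re‑face attack, setting C6 (R) and C6a.

Step 9
Reactants: 10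
Product: 11 (1R,2R)‑2‑ethenyl‑1‑{3‑methoxy‑4‑[(triisopropylsilyl)oxy]phenyl}butane‑1,4‑diol
Conditions: AcOH/THF/H2O (3:1:1), rt
Reagents that add atoms: none
Why: Mild acid hydrolysis removes the primary alkyl TBS ether while the aryl TIPS ether and the benzylic alcohol are untouched.

Step 10
Reactants: 11
Product: 12 (4R,5R)‑4‑ethenyl‑5‑{3‑methoxy‑4‑[(triisopropylsilyl)oxy]phenyl}oxolan‑2‑one (cis‑4,5)
Conditions: TEMPO (20 mol%), PhI(OAc)2 (2.5 equiv), CH2Cl2, rt
Reagents that add atoms: none
Why: TEMPO/BAIB oxidative lactonisation (primary alcohol → aldehyde → lactol → lactone) touches no stereocentre, and the anti diol necessarily gives the cis‑4‑vinyl‑5‑aryl lactone.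

Step 11
Reactants: 13 p‑cresol (4‑methylphenol)
Product: 14 4‑hydroxybenzaldehyde
Conditions: O2 (1 atm), CoCl2 (cat.), NaOH, MeOH, 60 °C
Reagents that add atoms: dioxygen, O=O
Why: Cobalt‑catalysed aerobic benzylic oxidation of the p‑cresolate (via the quinone methide) stops at the aldehyde.

Step 12
Reactants: 14
Product: 15 3‑bromo‑4‑hydroxybenzaldehyde
Conditions: Br2 (1.0 equiv), MeOH, 0 °C
Reagents that add atoms: bromine, BrBr
Why: Electrophilic bromination ortho to OH, since the para position is blocked and the CHO group directs meta to itself.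

Step 13
Reactants: 15
Product: 16 vanillin (4‑hydroxy‑3‑methoxybenzaldehyde)
Conditions: NaOMe, CuBr (cat.), DMF/MeOH, 110 °C
Reagents that add atoms: sodium methoxide, [Na+].[O-]C
Why: Copper‑catalysed Ullmann‑type methoxylation of the o‑bromophenoxide; the phenoxide deactivates the aldehyde towards Cannizzaro chemistry.

Step 14
Reactants: 16
Product: 17 4‑[(tert‑butyldimethylsilyl)oxy]‑3‑methoxybenzaldehyde
Conditions: TBSCl, imidazole, CH2Cl2, rt
Reagents that add atoms: tert‑butyldimethylsilyl chloride, CC(C)(C)[Si](C)(C)Cl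
Why: Phenol silylation; TBS is enough for the ring that enters late and sees only enolate, borohydride, NaH and periodate conditions.

Step 15 (key coupling)
Reactants: 12 lactone; 17 aldehyde
Product: 18 (3R,4S,5R)‑3‑[(S)‑{4‑[(tert‑butyldimethylsilyl)oxy]‑3‑methoxyphenyl}(hydroxy)methyl]‑4‑ethenyl‑5‑{3‑methoxy‑4‑[(triisopropylsilyl)oxy]phenyl}oxolan‑2‑one
Conditions: LDA, THF, −78 °C; ZnCl2; then 17, −78 → −40 °C; AcOH quench
Reagents that add atoms: none
Why: Lactone‑enolate aldol; the aldehyde adds to the face opposite the cis vinyl and aryl groups (3,4‑trans, sets C3a), and the fixed E(O)‑enolate in a Zimmerman–Traxler chair (zinc aldolate, also the thermodynamic isomer) gives the anti carbinol (sets C3 as S).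

Step 16
Reactants: 18
Product: 19 (1S,2S,3S,4R)‑1‑{4‑[(tert‑butyldimethylsilyl)oxy]‑3‑methoxyphenyl}‑3‑ethenyl‑2‑(hydroxymethyl)‑4‑{3‑methoxy‑4‑[(triisopropylsilyl)oxy]phenyl}butane‑1,4‑diol
Conditions: LiBH4, THF, 0 °C → rt
Reagents that add atoms: none
Why: Borohydride reduction of the lactone to the 1,4‑diol; aryl silyl ethers and the alkene are inert and no stereocentre is affected.

Step 17
Reactants: 19
Product: 20 (S)‑{(3S,4S,5R)‑4‑ethenyl‑5‑{3‑methoxy‑4‑[(triisopropylsilyl)oxy]phenyl}oxolan‑3‑yl}{4‑[(tert‑butyldimethylsilyl)oxy]‑3‑methoxyphenyl}methanol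
Conditions: (i) TsCl (1.1 equiv), pyridine, CH2Cl2, 0 °C; (ii) NaH, THF, 0 °C → rt
Reagents that add atoms: none
Why: Selective tosylation of the only primary OH, then 5‑exo‑tet Williamson closure by the C6 alkoxide (retention at C6, its C–O bond is not broken); the C3 alkoxide could only form an oxetane and does not compete.

Step 18
Reactants: 20
Product: 21 (1R,3S,3aS,6R,6aS)‑3‑{4‑[(tert‑butyldimethylsilyl)oxy]‑3‑methoxyphenyl}‑6‑{3‑methoxy‑4‑[(triisopropylsilyl)oxy]phenyl}tetrahydro‑1H,3H‑furo[3,4‑c]furan‑1‑ol (in equilibrium with its open hydroxy‑aldehyde form)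
Conditions: OsO4 (2 mol%), NaIO4, 2,6‑lutidine, dioxane/H2O (3:1), rt
Reagents that add atoms: osmium tetroxide, O=[Os](=O)(=O)=O, with sodium periodate, [Na+].[O-]I(=O)(=O)=O; water, O
Why: Lemieux–Johnson cleavage turns the vinyl group into the C1 aldehyde, which is trapped by the free C3–OH as the hemiacetal; C1 equilibrates to the anomer with OH trans to the C6a–C6 bond (1R), and near‑neutral conditions protect the α‑centre C6a.

Step 19
Reactants: 21
Product: 22 (1R,3S,3aS,6R,6aS)‑3,6‑bis(4‑hydroxy‑3‑methoxyphenyl)tetrahydro‑1H,3H‑furo[3,4‑c]furan‑1‑ol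
Conditions: TBAF/AcOH (1:1), THF, 0 °C
Reagents that add atoms: none
Why: Buffered fluoride removes both aryl silyl ethers without breaking any C–O or C–C bond at a stereocentre and without base‑induced epimerisation at C6a.

**Compound list**
1 | catechol | Oc1ccccc1O | starting material
2 | guaiacol | COc1ccccc1O | intermediate
3 | 4‑bromo‑2‑methoxyphenol | COc1cc(Br)ccc1O | intermediate
4 | (4‑bromo‑2‑methoxyphenoxy)triisopropylsilane | COc1cc(Br)ccc1O[Si](C(C)C)(C(C)C)C(C)C | intermediate
5 | 3‑methoxy‑4‑(triisopropylsilyloxy)benzaldehyde | COc1cc(C=O)ccc1O[Si](C(C)C)(C(C)C)C(C)C | intermediate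
6 | but‑3‑yn‑1‑ol | C#CCCO | starting material
7 | (but‑3‑yn‑1‑yloxy)(tert‑butyl)dimethylsilane | C#CCCO[Si](C)(C)C(C)(C)C | intermediate
8 | (E)‑4‑(TBSO)but‑1‑enyl‑Bpin | CC(C)(C)[Si](C)(C)OCC/C=C/B1OC(C)(C)C(C)(C)O1 | intermediate
9 | (E)‑5‑(TBSO)pent‑2‑enyl‑Bpin | CC(C)(C)[Si](C)(C)OCC/C=C/CB1OC(C)(C)C(C)(C)O1 | intermediate
10 | (1R,2R)‑anti homoallylic alcohol | CC(C)(C)[Si](C)(C)OCC[C@H](C=C)[C@@H](O)c1ccc(O[Si](C(C)C)(C(C)C)C(C)C)c(OC)c1 | intermediate
11 | (1R,2R)‑2‑ethenyl‑1‑arylbutane‑1,4‑diol | OCC[C@H](C=C)[C@@H](O)c1ccc(O[Si](C(C)C)(C(C)C)C(C)C)c(OC)c1 | intermediate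
12 | (4R,5R)‑cis‑4‑ethenyl‑5‑aryl‑oxolan‑2‑one | C=C[C@H]1CC(=O)O[C@H]1c1ccc(O[Si](C(C)C)(C(C)C)C(C)C)c(OC)c1 | intermediate
13 | p‑cresol | Cc1ccc(O)cc1 | starting material
14 | 4‑hydroxybenzaldehyde | O=Cc1ccc(O)cc1 | intermediate
15 | 3‑bromo‑4‑hydroxybenzaldehyde | O=Cc1ccc(O)c(Br)c1 | intermediate
16 | vanillin | COc1cc(C=O)ccc1O | intermediate
17 | 4‑(tert‑butyldimethylsilyloxy)‑3‑methoxybenzaldehyde | COc1cc(C=O)ccc1O[Si](C)(C)C(C)(C)C | intermediate
18 | (3R,4S,5R)‑aldol lactone with (S)‑carbinol | COc1cc(ccc1O[Si](C)(C)C(C)(C)C)[C@@H](O)[C@@H]1C(=O)O[C@@H](c2ccc(O[Si](C(C)C)(C(C)C)C(C)C)c(OC)c2)[C@H]1C=C | intermediate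
19 | (1S,2S,3S,4R)‑triol | COc1cc(ccc1O[Si](C)(C)C(C)(C)C)[C@@H](O)[C@H](CO)[C@H](C=C)[C@@H](O)c1ccc(O[Si](C(C)C)(C(C)C)C(C)C)c(OC)c1 | intermediate
20 | (S)‑carbinol on (3S,4S,5R)‑4‑ethenyl‑5‑aryl‑oxolane | COc1cc(ccc1O[Si](C)(C)C(C)(C)C)[C@@H](O)[C@@H]1CO[C@@H](c2ccc(O[Si](C(C)C)(C(C)C)C(C)C)c(OC)c2)[C@H]1C=C | intermediate
21 | bis‑silyl (1R,3S,3aS,6R,6aS)‑lactol | COc1cc([C@H]2O[C@@H](O)[C@H]3[C@H]2CO[C@H]3c2ccc(O[Si](C(C)C)(C(C)C)C(C)C)c(OC)c2)ccc1O[Si](C)(C)C(C)(C)C | intermediate
22 | (1R,3S,3aS,6R,6aS)‑3,6‑bis(4‑hydroxy‑3‑methoxyphenyl)tetrahydro‑1H,3H‑furo[3,4‑c]furan‑1‑ol | COc1cc([C@H]2O[C@@H](O)[C@H]3[C@H]2CO[C@H]3c2ccc(O)c(OC)c2)ccc1O | target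

**Totals**
Total steps: 19. Longest linear sequence: 12 (steps 1–4, 8–10, 15–19), i.e. 12/19 ≈ 0.63.

**Three steps most likely to fail**
- Step 15 (aldol): the carbinol (C3) diastereoselectivity may be modest and the adduct can revert by retro‑aldol. Fallback: C‑acylate the enolate of 12 with the acyl imidazole of the acid derived from 17, then set C3 by catalyst‑controlled Ru–TsDPEN asymmetric transfer hydrogenation of the α‑aroyl lactone (the α‑centre equilibrates to trans).
- Step 8 (allylboration): ee and dr with the functionalised boronate are not guaranteed. Fallback: Ir‑catalysed (Krische) anti‑(hydroxymethyl)allylation of 5 with the cyclic carbonate of cis‑but‑2‑ene‑1,4‑diol gives the same anti vinyl carbinol diad; one‑carbon homologation of its CH2OH (tosylate, cyanide, acidic Pinner lactonisation) then reaches 12.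
- Step 18 (and the nature of 21/22): the trans‑fused lactol is strained, so it may sit largely as the open hydroxy‑aldehyde, and C6a can epimerise towards a cis‑fused isomer if base is present. Fallback: oxidise the aldehyde at the silylated stage to the acid (Pinnick), force the trans‑fused γ‑lactone closed by carboxyl activation (Yamaguchi), and generate the lactol by DIBAL‑H reduction at −78 °C just before the buffered desilylation.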